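**Strategy**

- Feature: in the quinone ring (C1=O, C2–OMe, C3–OH, C4=O, C5–Me, C6–hexaprenyl) the oxygen-bearing arc C1–C2–C3–C4 is a squaric acid unit and C5=C6 is a trisubstituted alkene, so the ring can be cut at C1–C6 and C4–C5.
- Retrosynthesis: C1–C6 is cut first (thermal ring expansion of a 4-alkenyl-4-hydroxycyclobutenone). The OH/OMe difference at C3/C2 is then traced back to the vinylogous ester carbon of the four-membered ring. C4–C5 is cut next (alkenyllithium plus dimethyl squarate). The chain is cut at the vinyl C–I bond, at the propynyl–C1′ bond and at C12′–C13′ into two farnesol-derived C15 halves.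
- Forward: C15 sulfone + C15 bromide → C30 hexaprenol → bromide → C33 skipped enyne → E vinyl iodide. The chain-bearing alkenyllithium is added to dimethyl squarate, one methoxyl is exchanged for a silyloxy group, and the six-membered ring (the only ring) is closed last and oxidised to the quinone.
- Stereochemistry: there is no stereocentre. Four E alkenes come unchanged from two molecules of (2E,6E)-farnesol and the fifth from the E-selective allylic oxidation of the head half. The vinyl iodide geometry and the racemic sulfone and carbinol carbons are erased on the way.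

Key step: step 14

Remark: Hex denotes the all-E hexaprenyl group, (2E,6E,10E,14E,18E)-3,7,11,15,19,23-hexamethyltetracosa-2,6,10,14,18,22-hexaen-1-yl. The ring labels C1–C6 used in the Why lines are those of the first line above (cyclobutenone C1–C4 keep their labels in the quinone), not the locants of the names. Enol 20 is a racemate whose two enol forms are mirror images, so it is drawn as one compound.

**Step 1**
Reactants: 1 (2E,6E)-farnesol
Product: 2 (2E,6E)-farnesyl bromide
Conditions: PBr3 (0.4 equiv), pyridine (cat.), Et2O, −10 °C; used crude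
Reagents that add atoms: phosphorus tribromide, BrP(Br)Br
Why: Bromination of a primary allylic alcohol with PBr3 (SN2 displacement of the phosphite ester by bromide) at low temperature should give the primary bromide without allylic transposition or loss of the 2E geometry.

**Step 2**
Reactants: 2 (2E,6E)-farnesyl bromide
Product: 3 (2E,6E)-farnesyl phenyl sulfone
Conditions: PhSO2Na, DMF, rt
Reagents that add atoms: sodium benzenesulfinate, [Na+].[O-]S(=O)c1ccccc1
Why: SN2 S-alkylation of the sulfinate anion by the primary allylic bromide in a dipolar aprotic solvent is the standard route to allylic sulfones and leaves both alkenes untouched.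

**Step 3**
Reactants: 1 (2E,6E)-farnesol
Product: 5 (2E,6E)-farnesyl benzyl ether, via sodium farnesolate 4 (not isolated)
Conditions: NaH, THF, 0 °C; BnBr, Bu4NI (cat.), 0 °C to rt
Reagents that add atoms: benzyl bromide, BrCc1ccccc1
Why: Williamson ether synthesis, the benzyl group being chosen because it survives steps 4 to 6 and falls together with the sulfonyl group in step 7.

**Step 4**
Reactants: 5 (2E,6E)-farnesyl benzyl ether
Product: 7 (2E,6E,10E)-12-hydroxyfarnesyl benzyl ether, via enal 6 (not isolated)
Conditions: SeO2 (cat.), t-BuOOH, salicylic acid (cat.), CH2Cl2, 0 °C to rt, stopped at partial conversion; crude treated with NaBH4, MeOH, 0 °C; unreacted 5 recycled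
Reagents that add atoms: selenium dioxide, O=[Se]=O; tert-butyl hydroperoxide, CC(C)(C)OO
Why: Catalytic SeO2 allylic oxidation (Riley oxidation: ene reaction then [2,3]-sigmatropic shift) should attack the E-methyl of the terminal, most electron-rich and least hindered trisubstituted alkene, the sigmatropic step fixing the new alkene as 10E, and the borohydride treatment returns the over-oxidised portion (enal 6) to the same allylic alcohol.

**Step 5**
Reactants: 7 (2E,6E,10E)-12-hydroxyfarnesyl benzyl ether
Product: 8 (2E,6E,10E)-12-bromofarnesyl benzyl ether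
Conditions: PBr3 (0.4 equiv), pyridine (cat.), Et2O, −10 °C
Reagents that add atoms: phosphorus tribromide, BrP(Br)Br
Why: PBr3 bromination of a primary allylic alcohol as in step 1, under which the benzyl ether and the E alkenes should be inert.

**Step 6**
Reactants: 3 (2E,6E)-farnesyl phenyl sulfone; 8 (2E,6E,10E)-12-bromofarnesyl benzyl ether
Product: 10 racemic 13-(phenylsulfonyl)-Hex benzyl ether (C30 sulfone), via lithiated sulfone 9 (not isolated)
Conditions: 3, n-BuLi, THF/DMPU, −78 °C; then 8, −78 to −20 °C
Reagents that add atoms: none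
Why: Alkylation of a sulfonyl-stabilised allyl carbanion at its α-carbon by SN2 attack on the primary allylic bromide (sulfone coupling of terpenoid halves) joins the two C15 units without touching an alkene, and the new sulfone-bearing stereocentre forms as a racemate that is removed in step 7.

**Step 7**
Reactants: 10 racemic 13-(phenylsulfonyl)-Hex benzyl ether
Product: 11 all-E hexaprenol (Hex–OH)
Conditions: Li, EtNH2/THF, −78 °C; MeOH quench
Reagents that add atoms: none
Why: Dissolving-metal reduction (Benkeser-type) cleaves the allylic C–S bond and the benzylic C–O bond by electron transfer in one operation, a combination long used for polyprenols, and at −78 °C the isolated trisubstituted alkenes should not be reduced.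

**Step 8**
Reactants: 11 all-E hexaprenol
Product: 12 all-E hexaprenyl bromide (Hex–Br)
Conditions: PBr3 (0.4 equiv), pyridine (cat.), Et2O, −10 °C; used crude
Reagents that add atoms: phosphorus tribromide, BrP(Br)Br
Why: PBr3 bromination of a primary allylic alcohol as in step 1, with the bromide taken on at once because polyprenyl bromides do not keep.

**Step 9**
Reactants: 12 all-E hexaprenyl bromide; 13 1-propynylmagnesium bromide
Product: 14 1-Hex-prop-1-yne (C33 skipped enyne)
Conditions: 13 (1.5 equiv), CuI (10 mol%), THF, 0 °C to rt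
Reagents that add atoms: none
Why: Copper-catalysed coupling of an alkynyl Grignard reagent with a primary allylic bromide, in which the alkynylcopper species should substitute at the unhindered α-carbon (SN2) and not at the fully substituted γ-carbon, so the 2E alkene of the chain stays intact.

**Step 10**
Reactants: 14 1-Hex-prop-1-yne
Product: 16 (E)-2-iodo-1-Hex-prop-1-ene, via alkenylzirconocene chloride 15 (not isolated)
Conditions: Cp2Zr(H)Cl (2 equiv), THF, rt then 45 °C; I2, THF, 0 °C, dark; chromatography to remove any 3-iodo regioisomer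
Reagents that add atoms: iodine, [I][I]
Why: Hydrozirconation–iodination, in which Cp2Zr(H)Cl adds H and Zr syn across the alkyne, excess reagent and gentle warming equilibrate the adducts toward zirconium on the methyl-bearing carbon away from the branched chain, and iodine cleaves the C–Zr bond with retention to the E iodide while the trisubstituted alkenes stay inert.

**Step 11**
Reactants: 16 (E)-2-iodo-1-Hex-prop-1-ene; 17 dimethyl squarate
Product: 19 racemic 4-hydroxy-2,3-dimethoxy-4-[(E)-1-Hex-prop-1-en-2-yl]cyclobut-2-en-1-one, via alkenyllithium 18 (not isolated)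
Conditions: t-BuLi (2.05 equiv), THF, −78 °C; cannulated into 17 (1.3 equiv), THF, −78 °C; AcOH in THF, −78 °C
Reagents that add atoms: none
Why: Iodine–lithium exchange with retention of alkene geometry followed by 1,2-addition of the alkenyllithium to one of the two equivalent squarate carbonyls at −78 °C (inverse addition suppresses a second addition) forms the C4–C5 bond, and the carbinol stereocentre arises as a racemate that is erased in step 14.

**Step 12**
Reactants: 19 racemic 4-hydroxy-2,3-dimethoxy-4-[(E)-1-Hex-prop-1-en-2-yl]cyclobut-2-en-1-one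
Product: 20 racemic 3,4-dihydroxy-2-methoxy-4-[(E)-1-Hex-prop-1-en-2-yl]cyclobut-2-en-1-one
Conditions: LiOH·H2O (2.2 equiv), THF/H2O, 0 °C; cold dilute HCl to pH 4, extraction; used at once
Reagents that add atoms: lithium hydroxide, [Li+].[OH-]
Why: Proposed new method: hydroxide should add to C3, the β-carbon of the β-methoxy enone (a vinylogous ester), and expel methoxide, whereas the C2 methoxyl is an α-alkoxy enol ether with no acceptor carbon and cannot react this way; the product is at once deprotonated to a 1,3-dionate with a mirror plane through C2 and C4, whose charge shuts off further attack, and the C4 alkoxide has no stabilised carbanion to release by retro-aldol cleavage; the closest known reaction types are the half-saponification of dialkyl squarates to alkyl hydrogen squarates and the base hydrolysis of 3-alkoxy enones to 1,3-diones.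

**Step 13**
Reactants: 20 racemic 3,4-dihydroxy-2-methoxy-4-[(E)-1-Hex-prop-1-en-2-yl]cyclobut-2-en-1-one
Product: 21 racemic 4-hydroxy-2-methoxy-3-(triisopropylsilyloxy)-4-[(E)-1-Hex-prop-1-en-2-yl]cyclobut-2-en-1-one
Conditions: i-Pr3SiCl (1.1 equiv), Et3N (1.5 equiv), CH2Cl2, 0 °C; filtration through Et3N-deactivated silica
Reagents that add atoms: triisopropylsilyl chloride, CC(C)[Si](Cl)(C(C)C)C(C)C
Why: O-silylation of a vinylogous acid (silyl enol ether formation from a 1,3-dione enol) should be far faster than silylation of the hindered tertiary C4 hydroxyl, and because of the mirror plane of the dionate either enol oxygen gives the same constitution.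

**Step 14**
Reactants: 21 racemic 4-hydroxy-2-methoxy-3-(triisopropylsilyloxy)-4-[(E)-1-Hex-prop-1-en-2-yl]cyclobut-2-en-1-one
Product: 24 6-Hex-2-methoxy-5-methyl-3-(triisopropylsilyloxy)benzene-1,4-diol, via dienylketene 22 (not isolated), via cyclohexadienone 23 (not isolated)
Conditions: degassed toluene (0.01 M), 110 °C, Ar; concentrated under Ar and used crude
Reagents that add atoms: none
Why: Heating should open the C1–C4 bond of the cyclobutenone by a conrotatory 4π electrocyclic reaction to the (3Z)-dienylketene 22, whose ketene carbon C1 then bonds to the alkene terminus C6 in a thermally allowed disrotatory 6π electrocyclisation that closes the six-membered carbocycle (the only ring of the target) as cyclohexadienone 23, and enolisation gives hydroquinone 24. The closest known reaction is the thermal ring expansion of 4-alkenyl-4-hydroxy-2,3-dialkoxycyclobutenones from squarates to hydroquinones (Moore rearrangement), and 3-triisopropylsilyloxy-4-vinylcyclobutenones pass through the same opening and closure with silicon retained in the Danheiser benzannulation with silyloxyalkynes. The only new stereocentre, C6 of 23, is transient and is erased by aromatisation, as are the carbinol centre and the vinyl geometry. The step needs the alkenyl group to rotate inward toward the ketene, which the strong outward preference of the C4 hydroxyl donor should secure (torquoselectivity), and an unencumbered closing terminus, which the E geometry provides by placing H inside and the chain CH2 outside. The OH/OMe regiochemistry is carried in from 21 and not decided here: C2–OMe ends between C1–OH and C3, C3–OSi next to C4–OH and hence next to C5–Me, and a silyl shift to a neighbouring oxygen would still converge in step 15. Neutral, dilute, oxygen-free conditions should spare the polyene and the air-sensitive hydroquinone.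

**Step 15**
Reactants: 24 6-Hex-2-methoxy-5-methyl-3-(triisopropylsilyloxy)benzene-1,4-diol
Product: 26 3-demethylubiquinone-6 (2-Hex-5-hydroxy-6-methoxy-3-methyl-1,4-benzoquinone), via benzenetriol 25 (not isolated)
Conditions: Bu4NF/AcOH (1:1), THF, 0 °C, Ar; then Ag2O, rt; aqueous wash at pH 3
Reagents that add atoms: none
Why: Fluoride cleavage of the aryl silyl ether should give benzene-1,2,4-triol 25 wherever the silyl group sits, and Ag2O oxidation of this electron-rich triol should give the hydroxy-para-quinone (the tautomer preferred over the ortho-quinone), with the acetic acid buffer guarding the quinone against base-induced cyclisation onto the side chain.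

**Compound list**

1 | (2E,6E)-farnesol | OC/C=C(\C)CC/C=C(\C)CCC=C(C)C | starting material
2 | (2E,6E)-farnesyl bromide | BrC/C=C(\C)CC/C=C(\C)CCC=C(C)C | intermediate
3 | (2E,6E)-farnesyl phenyl sulfone | O=S(=O)(c1ccccc1)C/C=C(\C)CC/C=C(\C)CCC=C(C)C | intermediate
4 | sodium (2E,6E)-farnesolate | [Na+].[O-]C/C=C(\C)CC/C=C(\C)CCC=C(C)C | intermediate (not isolated)
5 | (2E,6E)-farnesyl benzyl ether | c1ccccc1COC/C=C(\C)CC/C=C(\C)CCC=C(C)C | intermediate
6 | (2E,6E,10E)-12-(benzyloxy)-2,6,10-trimethyldodeca-2,6,10-trienal | c1ccccc1COC/C=C(\C)CC/C=C(\C)CC/C=C(\C)C=O | intermediate (not isolated)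
7 | (2E,6E,10E)-12-hydroxyfarnesyl benzyl ether [(2E,6E,10E)-12-(benzyloxy)-2,6,10-trimethyldodeca-2,6,10-trien-1-ol] | c1ccccc1COC/C=C(\C)CC/C=C(\C)CC/C=C(\C)CO | intermediate
8 | (2E,6E,10E)-12-bromofarnesyl benzyl ether | c1ccccc1COC/C=C(\C)CC/C=C(\C)CC/C=C(\C)CBr | intermediate
9 | α-lithio (2E,6E)-farnesyl phenyl sulfone | [Li]C(/C=C(\C)CC/C=C(\C)CCC=C(C)C)S(=O)(=O)c1ccccc1 | intermediate (not isolated)
10 | racemic (2E,6E,10E,14E,18E)-1-(benzyloxy)-3,7,11,15,19,23-hexamethyl-13-(phenylsulfonyl)tetracosa-2,6,10,14,18,22-hexaene | c1ccccc1COC/C=C(\C)CC/C=C(\C)CC/C=C(\C)CC(S(=O)(=O)c1ccccc1)/C=C(\C)CC/C=C(\C)CCC=C(C)C | intermediate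
11 | all-E hexaprenol | OC/C=C(\C)CC/C=C(\C)CC/C=C(\C)CC/C=C(\C)CC/C=C(\C)CCC=C(C)C | intermediate
12 | all-E hexaprenyl bromide | BrC/C=C(\C)CC/C=C(\C)CC/C=C(\C)CC/C=C(\C)CC/C=C(\C)CCC=C(C)C | intermediate
13 | 1-propynylmagnesium bromide | CC#C[Mg]Br | starting material
14 | 1-Hex-prop-1-yne [(5E,9E,13E,17E,21E)-6,10,14,18,22,26-hexamethylheptacosa-5,9,13,17,21,25-hexaen-2-yne] | CC#CC/C=C(\C)CC/C=C(\C)CC/C=C(\C)CC/C=C(\C)CC/C=C(\C)CCC=C(C)C | intermediate
15 | chlorobis(cyclopentadienyl)[(E)-1-Hex-prop-1-en-2-yl]zirconium | C/C(=C\C/C=C(\C)CC/C=C(\C)CC/C=C(\C)CC/C=C(\C)CC/C=C(\C)CCC=C(C)C)[Zr](Cl)(C1C=CC=C1)C1C=CC=C1 | intermediate (not isolated)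
16 | (E)-2-iodo-1-Hex-prop-1-ene | C/C(I)=C\C/C=C(\C)CC/C=C(\C)CC/C=C(\C)CC/C=C(\C)CC/C=C(\C)CCC=C(C)C | intermediate
17 | dimethyl squarate | COC1=C(OC)C(=O)C1=O | starting material
18 | (Z)-1-Hex-prop-1-en-2-yllithium | C/C([Li])=C\C/C=C(\C)CC/C=C(\C)CC/C=C(\C)CC/C=C(\C)CC/C=C(\C)CCC=C(C)C | intermediate (not isolated)
19 | racemic 4-hydroxy-2,3-dimethoxy-4-[(E)-1-Hex-prop-1-en-2-yl]cyclobut-2-en-1-one | C/C(=C\C/C=C(\C)CC/C=C(\C)CC/C=C(\C)CC/C=C(\C)CC/C=C(\C)CCC=C(C)C)C1(O)C(OC)=C(OC)C1=O | intermediate
20 | racemic 3,4-dihydroxy-2-methoxy-4-[(E)-1-Hex-prop-1-en-2-yl]cyclobut-2-en-1-one | C/C(=C\C/C=C(\C)CC/C=C(\C)CC/C=C(\C)CC/C=C(\C)CC/C=C(\C)CCC=C(C)C)C1(O)C(O)=C(OC)C1=O | intermediate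
21 | racemic 4-hydroxy-2-methoxy-3-(triisopropylsilyloxy)-4-[(E)-1-Hex-prop-1-en-2-yl]cyclobut-2-en-1-one | C/C(=C\C/C=C(\C)CC/C=C(\C)CC/C=C(\C)CC/C=C(\C)CC/C=C(\C)CCC=C(C)C)C1(O)C(O[Si](C(C)C)(C(C)C)C(C)C)=C(OC)C1=O | intermediate
22 | (3Z,5E)-6-Hex-4-hydroxy-2-methoxy-5-methyl-3-(triisopropylsilyloxy)hexa-1,3,5-trien-1-one | O=C=C(OC)/C(O[Si](C(C)C)(C(C)C)C(C)C)=C(O)\C(C)=C\C/C=C(\C)CC/C=C(\C)CC/C=C(\C)CC/C=C(\C)CC/C=C(\C)CCC=C(C)C | intermediate (not isolated)
23 | racemic 6-Hex-4-hydroxy-2-methoxy-5-methyl-3-(triisopropylsilyloxy)cyclohexa-2,4-dien-1-one | O=C1C(OC)=C(O[Si](C(C)C)(C(C)C)C(C)C)C(O)=C(C)C1C/C=C(\C)CC/C=C(\C)CC/C=C(\C)CC/C=C(\C)CC/C=C(\C)CCC=C(C)C | intermediate (not isolated)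
24 | 6-Hex-2-methoxy-5-methyl-3-(triisopropylsilyloxy)benzene-1,4-diol | COc1c(O)c(C/C=C(\C)CC/C=C(\C)CC/C=C(\C)CC/C=C(\C)CC/C=C(\C)CCC=C(C)C)c(C)c(O)c1O[Si](C(C)C)(C(C)C)C(C)C | intermediate
25 | 5-Hex-3-methoxy-6-methylbenzene-1,2,4-triol | COc1c(O)c(C/C=C(\C)CC/C=C(\C)CC/C=C(\C)CC/C=C(\C)CC/C=C(\C)CCC=C(C)C)c(C)c(O)c1O | intermediate (not isolated)
26 | 3-demethylubiquinone-6 (2-Hex-5-hydroxy-6-methoxy-3-methyl-1,4-benzoquinone) | COC1=C(O)C(=O)C(C)=C(C/C=C(\C)CC/C=C(\C)CC/C=C(\C)CC/C=C(\C)CC/C=C(\C)CCC=C(C)C)C1=O | target

**Step count**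

Total: 15 steps. Longest linear sequence: 13 steps (steps 3 to 15, from farnesol through the head half).

**Steps most likely to fail**

Step 12 (Proposed new method). The methoxyl exchange at C3 may be slower than base-induced ring opening of the C4 alkoxide, or the acidic enol may ionise at C4 and rearrange during acidification. The fallback uses known chemistry, sets out from 19 and gives up regiocontrol. Compound 19 is heated in toluene at 110 °C, the established ring expansion of 2,3-dimethoxy adducts, to give ubiquinol-6 F1. Ag2O oxidises this to ubiquinone-6 F2. One methoxyl, a vinylogous ester known to be exchanged by alkali, is then hydrolysed with one equivalent of NaOH in aqueous THF at 0 °C under argon. This should give 26 together with its regioisomer 2-Hex-6-hydroxy-5-methoxy-3-methyl-1,4-benzoquinone F3, to be separated by reversed-phase HPLC. The route is rejoined at 26.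

Step 14. At 110 °C the silyl group may shift to the adjacent C4 hydroxyl or be lost, after which the free vinylogous acid fragments. The hydroxyl may also rotate inward, so that the ketene lactonises to a butenolide instead of closing the ring. The fallback sets out from 20. O-alkylation with chloromethyl methyl ether and i-Pr2NEt (CH2Cl2, 0 °C) gives 4-hydroxy-2-methoxy-3-(methoxymethoxy)-4-[(E)-1-Hex-prop-1-en-2-yl]cyclobut-2-en-1-one F4, a 2,3-dialkoxy substrate of exactly the class on which the ring expansion is established and whose acetal cannot migrate. Thermolysis in toluene gives 6-Hex-2-methoxy-3-(methoxymethoxy)-5-methylbenzene-1,4-diol F5. Ag2O gives 2-Hex-6-methoxy-5-(methoxymethoxy)-3-methyl-1,4-benzoquinone F6. The vinylogous methoxymethyl ester is then cleaved with 0.1 M HCl in MeOH/THF at rt, rejoining the route at 26.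

Step 7. The delocalised allyl anion formed on C–S cleavage may be protonated at its γ-terminus, which moves the C14 double bond and scrambles its geometry, and partial over-reduction may occur. The fallback sets out from 10. Palladium-catalysed hydride substitution (PdCl2(dppp) cat., LiBHEt3, THF, 0 °C) removes the sulfonyl group through an allylpalladium hydride that delivers hydrogen to the less substituted terminus, giving all-E hexaprenyl benzyl ether F7. The benzyl group is then cleaved separately with lithium naphthalenide (LiC10H8) in THF at −25 °C, which returns to 11.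

**Further compounds**

F1 | step 12 | ubiquinol-6 | COc1c(OC)c(O)c(C/C=C(\C)CC/C=C(\C)CC/C=C(\C)CC/C=C(\C)CC/C=C(\C)CCC=C(C)C)c(C)c1O
F2 | step 12 | ubiquinone-6 | COC1=C(OC)C(=O)C(C/C=C(\C)CC/C=C(\C)CC/C=C(\C)CC/C=C(\C)CC/C=C(\C)CCC=C(C)C)=C(C)C1=O
F3 | step 12 | 2-Hex-6-hydroxy-5-methoxy-3-methyl-1,4-benzoquinone | COC1=C(O)C(=O)C(C/C=C(\C)CC/C=C(\C)CC/C=C(\C)CC/C=C(\C)CC/C=C(\C)CCC=C(C)C)=C(C)C1=O
F4 | step 14 | racemic 4-hydroxy-2-methoxy-3-(methoxymethoxy)-4-[(E)-1-Hex-prop-1-en-2-yl]cyclobut-2-en-1-one | C/C(=C\C/C=C(\C)CC/C=C(\C)CC/C=C(\C)CC/C=C(\C)CC/C=C(\C)CCC=C(C)C)C1(O)C(OCOC)=C(OC)C1=O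
F5 | step 14 | 6-Hex-2-methoxy-3-(methoxymethoxy)-5-methylbenzene-1,4-diol | COCOc1c(OC)c(O)c(C/C=C(\C)CC/C=C(\C)CC/C=C(\C)CC/C=C(\C)CC/C=C(\C)CCC=C(C)C)c(C)c1O
F6 | step 14 | 2-Hex-6-methoxy-5-(methoxymethoxy)-3-methyl-1,4-benzoquinone | COCOC1=C(OC)C(=O)C(C/C=C(\C)CC/C=C(\C)CC/C=C(\C)CC/C=C(\C)CC/C=C(\C)CCC=C(C)C)=C(C)C1=O
F7 | step 7 | all-E hexaprenyl benzyl ether | c1ccccc1COC/C=C(\C)CC/C=C(\C)CC/C=C(\C)CC/C=C(\C)CC/C=C(\C)CCC=C(C)C
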